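**Assumptions:** the drawn stereocentre is (S) (O > aryl > butyl > H). 1,3-Dimethoxy-5-pentylbenzene (olivetol dimethyl ether) and n-butylmagnesium chloride are bought. The route is a design and has not been run.

## Retrosynthetic overview

1. Target 14 ⇐ keto acid 12: the only stereocentre is set last, by catalyst-controlled asymmetric transfer hydrogenation of the aryl butyl ketone, then opening of the phthalide that forms.
2. Diaryl ether C–O bond of 12 ⇐ benzophenone 10: oxidative dearomatisation of ring A to a spirodienone (11), then retro-Claisen opening. The benzophenone C=O becomes the CO2H and the spiro C–O bond becomes the ether.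
3. Benzophenone 10 ⇐ tetramethyl ether 9 ⇐ aryllithium from 3,5-dimethoxybenzaldehyde (bromination, butyl Grignard) + 2,4-dimethoxy-6-pentylbenzaldehyde (formylation of olivetol dimethyl ether).
4. Rings: both benzene rings are bought. The only rings formed are transient: the spiro-benzofuranone (step 7), then the phthalide lactone (step 8); both are opened again.

## Route

**Step 1**
Reactants: 1 3,5-dimethoxybenzaldehyde
Product: 2 2-bromo-3,5-dimethoxybenzaldehyde
Conditions: NBS (1.05 equiv), MeCN, 0 °C → rt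
Reagents that add atoms: N-bromosuccinimide, O=C1CCC(=O)N1Br
Why: Electrophilic aromatic bromination; C2 is para to one methoxy and ortho to the other, whereas C4 is para to the deactivating formyl group, so the 2-bromo aldehyde forms selectively.

**Step 2**
Reactants: 2 2-bromo-3,5-dimethoxybenzaldehyde; 3 n-butylmagnesium chloride
Product: 4 1-(2-bromo-3,5-dimethoxyphenyl)pentan-1-ol (racemic)
Conditions: n-BuMgCl (1.2 equiv), THF, −20 → 0 °C; then H2O
Reagents that add atoms: none
Why: Grignard 1,2-addition to the aldehyde (the aryl bromide is inert to an alkyl Grignard at this temperature); the carbinol configuration is irrelevant because it is erased in step 5.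

**Step 3**
Reactants: 5 1,3-dimethoxy-5-pentylbenzene
Product: 6 2,4-dimethoxy-6-pentylbenzaldehyde
Conditions: POCl3 (1.5 equiv), DMF, 0 → 70 °C; then H2O
Reagents that add atoms: N,N-dimethylformamide, CN(C)C=O; water, O
Why: Vilsmeier–Haack formylation at the position para to one methoxy and ortho to the other, favoured over the position between the two methoxy groups (the minor 2,6-dimethoxy isomer is removed by chromatography).

**Step 4**
Reactants: 4 1-(2-bromo-3,5-dimethoxyphenyl)pentan-1-ol; 6 2,4-dimethoxy-6-pentylbenzaldehyde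
Product: 8 1-{2-[(2,4-dimethoxy-6-pentylphenyl)(hydroxy)methyl]-3,5-dimethoxyphenyl}pentan-1-ol (racemic diastereomer mixture), via aryllithium alkoxide 7 (not isolated)
Conditions: n-BuLi (2.2 equiv), THF, −78 °C; then 6, −78 → 0 °C; then H2O
Reagents that add atoms: none
Why: Deprotonation of the alcohol, then bromine–lithium exchange, gives a dianion whose aryllithium adds 1,2 to the non-enolisable aldehyde (organolithium addition, a standard entry to tetra-ortho-substituted diarylmethanols); no stereocontrol is needed.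

**Step 5**
Reactants: 8 the diol from step 4
Product: 9 1-[2-(2,4-dimethoxy-6-pentylbenzoyl)-3,5-dimethoxyphenyl]pentan-1-one
Conditions: Dess–Martin periodinane (3 equiv), pyridine, CH2Cl2, 0 °C → rt
Reagents that add atoms: none
Why: Dess–Martin oxidation of both benzylic carbinols; the intermediate hydroxy ketone can only go on to the 1,2-diacylbenzene because its cyclic hemiketal has no oxidisable C–H, and pyridine suppresses acid cyclodehydration of the 1,4-diol.

**Step 6**
Reactants: 9 the tetramethoxy diketone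
Product: 10 1-[2-(2,4-dihydroxy-6-pentylbenzoyl)-3,5-dihydroxyphenyl]pentan-1-one
Conditions: BBr3 (8 equiv), CH2Cl2, −78 → 0 °C; then H2O
Reagents that add atoms: none
Why: Lewis-acid cleavage of all four aryl methyl ethers (BBr3 demethylation); both ketones survive, and the reaction is kept cold to avoid acid-promoted aldol closure of the 1,2-diacylarene.

**Step 7**
Reactants: 10 the tetrahydroxy diketone
Product: 12 2-(2,4-dihydroxy-6-pentylphenoxy)-4-hydroxy-6-pentanoylbenzoic acid, via spirodienone 11 (not isolated)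
Conditions: PhI(OAc)2 (1.05 equiv), (CF3)2CHOH, −20 → 0 °C; evaporate; then LiOH (8 equiv), THF/H2O, argon, 0 °C → rt; then 1 M HCl
Reagents that add atoms: lithium hydroxide, [Li+].[OH-]
Why: Oxidative dearomatising phenol coupling with trivalent iodine (biomimetic grisadienone formation): the alkyl-substituted, more electron-rich ring A is oxidised and trapped at its acyl-bearing carbon by the ortho hydroxyl of ring B (five-membered spiro ring; ring B carries an extra acyl group and is harder to oxidise), after which hydroxide opens the non-enolisable spiro ketone by retro-Claisen cleavage, rearomatising ring A.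

**Step 8**
Reactants: 12 the keto acid
Product: 14 2-(2,4-dihydroxy-6-pentylphenoxy)-4-hydroxy-6-[(1S)-1-hydroxypentyl]benzoic acid (the target), via (S)-phthalide 13 (not isolated)
Conditions: RuCl[(S,S)-TsDPEN](p-cymene) (2 mol%), HCO2H/Et3N (5:2), DMF, 40 °C; then LiOH (6 equiv), THF/H2O, argon, 0 °C → rt; then 0.5 M HCl to pH 4–5 at 0 °C, cold extraction
Reagents that add atoms: lithium hydroxide, [Li+].[OH-]
Why: Noyori–Ikariya asymmetric transfer hydrogenation of the aryl n-alkyl ketone, where the (S,S) catalyst gives the (S) carbinol by the usual aryl/alkyl face discrimination; the carbinol lactonises in the acidic medium, and saponification (acyl–oxygen cleavage, stereocentre untouched) returns the open hydroxy acid.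

## Compound list

1 | 3,5-dimethoxybenzaldehyde | O=Cc1cc(OC)cc(OC)c1 | starting material
2 | 2-bromo-3,5-dimethoxybenzaldehyde | O=Cc1cc(OC)cc(OC)c1Br | intermediate
3 | n-butylmagnesium chloride | CCCC[Mg]Cl | starting material
4 | 1-(2-bromo-3,5-dimethoxyphenyl)pentan-1-ol (racemic) | CCCCC(O)c1cc(OC)cc(OC)c1Br | intermediate
5 | 1,3-dimethoxy-5-pentylbenzene (olivetol dimethyl ether) | CCCCCc1cc(OC)cc(OC)c1 | starting material
6 | 2,4-dimethoxy-6-pentylbenzaldehyde | CCCCCc1cc(OC)cc(OC)c1C=O | intermediate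
7 | lithium 1-(2-lithio-3,5-dimethoxyphenyl)pentan-1-olate (not isolated) | CCCCC(O[Li])c1cc(OC)cc(OC)c1[Li] | intermediate
8 | 1-{2-[(2,4-dimethoxy-6-pentylphenyl)(hydroxy)methyl]-3,5-dimethoxyphenyl}pentan-1-ol (diastereomer mixture) | CCCCCc1cc(OC)cc(OC)c1C(O)c1c(OC)cc(OC)cc1C(O)CCCC | intermediate
9 | 1-[2-(2,4-dimethoxy-6-pentylbenzoyl)-3,5-dimethoxyphenyl]pentan-1-one | CCCCCc1cc(OC)cc(OC)c1C(=O)c1c(OC)cc(OC)cc1C(=O)CCCC | intermediate
10 | 1-[2-(2,4-dihydroxy-6-pentylbenzoyl)-3,5-dihydroxyphenyl]pentan-1-one | CCCCCc1cc(O)cc(O)c1C(=O)c1c(O)cc(O)cc1C(=O)CCCC | intermediate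
11 | 2',6-dihydroxy-4-pentanoyl-6'-pentyl-3H-spiro[1-benzofuran-2,1'-cyclohexa-2',5'-diene]-3,4'-dione (racemic at the spiro carbon; not isolated) | CCCCCC1=CC(=O)C=C(O)C12Oc1cc(O)cc(C(=O)CCCC)c1C2=O | intermediate
12 | 2-(2,4-dihydroxy-6-pentylphenoxy)-4-hydroxy-6-pentanoylbenzoic acid | CCCCCc1cc(O)cc(O)c1Oc1cc(O)cc(C(=O)CCCC)c1C(=O)O | intermediate
13 | (3S)-3-butyl-7-(2,4-dihydroxy-6-pentylphenoxy)-5-hydroxy-2-benzofuran-1(3H)-one (not isolated) | CCCC[C@@H]1OC(=O)c2c(Oc3c(O)cc(O)cc3CCCCC)cc(O)cc21 | intermediate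
14 | 2-(2,4-dihydroxy-6-pentylphenoxy)-4-hydroxy-6-[(1S)-1-hydroxypentyl]benzoic acid | CCCCCc1cc(O)cc(O)c1Oc1cc(O)cc([C@@H](O)CCCC)c1C(=O)O | target

## Step count and risks

Total steps: 8. Longest linear sequence: 7 (1 → 2 → 4 → 8 → 9 → 10 → 12 → 14).

**Step 7 (most likely to fail).** Both rings of 10 carry free ortho and para hydroxyls, so the direction of the spirocyclisation rests only on ring A being the more electron-rich ring. Dearomatising ring B instead would give the isomeric ether with the CO2H on the pentyl ring. The fallback enforces the direction with protecting groups; it sets out from 6 and 4 and comes back at 12. Aldehyde 6 is demethylated with BBr3 to 2,4-dihydroxy-6-pentylbenzaldehyde F1, which is protected (NaH, MOMCl, DMF) as 2,4-bis(methoxymethoxy)-6-pentylbenzaldehyde F2. Aryllithium 7, made from 4 as in step 4, adds to F2 to give 1-{2-[[2,4-bis(methoxymethoxy)-6-pentylphenyl](hydroxy)methyl]-3,5-dimethoxyphenyl}pentan-1-ol F3, and Dess–Martin oxidation gives 1-{2-[2,4-bis(methoxymethoxy)-6-pentylbenzoyl]-3,5-dimethoxyphenyl}pentan-1-one F4. BCl3 (CH2Cl2, −78 → 0 °C) removes both MOM groups and only the carbonyl-chelated ortho methyl ether of ring B, giving 1-[2-(2,4-dihydroxy-6-pentylbenzoyl)-3-hydroxy-5-methoxyphenyl]pentan-1-one F5. In F5 ring B keeps its para methyl ether, so only ring A can be dearomatised through a free para hydroxyl. PhI(OAc)2 then LiOH, as in step 7, gives 2',-hydroxy-6-methoxy-4-pentanoyl-6'-pentyl-3H-spiro[1-benzofuran-2,1'-cyclohexa-2',5'-diene]-3,4'-dione F6 (not isolated) and from it 2-(2,4-dihydroxy-6-pentylphenoxy)-4-methoxy-6-pentanoylbenzoic acid F7. BBr3 cleaves the last methyl ether to give 12.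

**Step 4.** Joining a di-ortho-substituted aryllithium to a di-ortho-substituted aldehyde may be slow or low-yielding. The fallback makes the same C–C bond intramolecularly (anionic homo-Fries acyl transfer); it sets out from 6 and 4 and comes back at 9. Aldehyde 6 is oxidised (NaClO2, NaH2PO4, 2-methyl-2-butene) to 2,4-dimethoxy-6-pentylbenzoic acid F8 and converted with oxalyl chloride into 2,4-dimethoxy-6-pentylbenzoyl chloride F9. The lithium alkoxide of 4 (1 equiv n-BuLi, −78 °C) is acylated with F9 to give 1-(2-bromo-3,5-dimethoxyphenyl)pentyl 2,4-dimethoxy-6-pentylbenzoate F10. n-BuLi at −78 °C then effects bromine–lithium exchange and 1,4 O→C acyl migration through a five-membered transition state, giving [2-(1-hydroxypentyl)-4,6-dimethoxyphenyl](2,4-dimethoxy-6-pentylphenyl)methanone F11. Dess–Martin oxidation of F11 gives 9.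

**Step 8.** The ortho-carboxy, polyphenolic ketone may reduce slowly or with eroded ee, and the product relactonises readily in acid, hence the cold pH 4–5 isolation. The fallback sets the stereocentre by C=C rather than C=O reduction; it sets out from 12 and comes back at 13. Keto acid 12 is dehydrated (TsOH, toluene, reflux, water removal) to (Z)-3-butylidene-7-(2,4-dihydroxy-6-pentylphenoxy)-5-hydroxy-2-benzofuran-1(3H)-one F12. Its exocyclic enol-lactone double bond is hydrogenated enantioselectively ([Ir(cod)Cl]2 with a chiral spiro phosphine–oxazoline ligand, H2), the ligand enantiomer being chosen to give (S)-13. The LiOH opening of step 8 then follows.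

## Further compounds

F1 | step 7 | 2,4-dihydroxy-6-pentylbenzaldehyde | CCCCCc1cc(O)cc(O)c1C=O
F2 | step 7 | 2,4-bis(methoxymethoxy)-6-pentylbenzaldehyde | CCCCCc1cc(OCOC)cc(OCOC)c1C=O
F3 | step 7 | 1-{2-[[2,4-bis(methoxymethoxy)-6-pentylphenyl](hydroxy)methyl]-3,5-dimethoxyphenyl}pentan-1-ol | CCCCCc1cc(OCOC)cc(OCOC)c1C(O)c1c(OC)cc(OC)cc1C(O)CCCC
F4 | step 7 | 1-{2-[2,4-bis(methoxymethoxy)-6-pentylbenzoyl]-3,5-dimethoxyphenyl}pentan-1-one | CCCCCc1cc(OCOC)cc(OCOC)c1C(=O)c1c(OC)cc(OC)cc1C(=O)CCCC
F5 | step 7 | 1-[2-(2,4-dihydroxy-6-pentylbenzoyl)-3-hydroxy-5-methoxyphenyl]pentan-1-one | CCCCCc1cc(O)cc(O)c1C(=O)c1c(O)cc(OC)cc1C(=O)CCCC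
F6 | step 7 | 2'-hydroxy-6-methoxy-4-pentanoyl-6'-pentyl-3H-spiro[1-benzofuran-2,1'-cyclohexa-2',5'-diene]-3,4'-dione | CCCCCC1=CC(=O)C=C(O)C12Oc1cc(OC)cc(C(=O)CCCC)c1C2=O
F7 | step 7 | 2-(2,4-dihydroxy-6-pentylphenoxy)-4-methoxy-6-pentanoylbenzoic acid | CCCCCc1cc(O)cc(O)c1Oc1cc(OC)cc(C(=O)CCCC)c1C(=O)O
F8 | step 4 | 2,4-dimethoxy-6-pentylbenzoic acid | CCCCCc1cc(OC)cc(OC)c1C(=O)O
F9 | step 4 | 2,4-dimethoxy-6-pentylbenzoyl chloride | CCCCCc1cc(OC)cc(OC)c1C(=O)Cl
F10 | step 4 | 1-(2-bromo-3,5-dimethoxyphenyl)pentyl 2,4-dimethoxy-6-pentylbenzoate | CCCCCc1cc(OC)cc(OC)c1C(=O)OC(CCCC)c1cc(OC)cc(OC)c1Br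
F11 | step 4 | [2-(1-hydroxypentyl)-4,6-dimethoxyphenyl](2,4-dimethoxy-6-pentylphenyl)methanone | CCCCCc1cc(OC)cc(OC)c1C(=O)c1c(OC)cc(OC)cc1C(O)CCCC
F12 | step 8 | (Z)-3-butylidene-7-(2,4-dihydroxy-6-pentylphenoxy)-5-hydroxy-2-benzofuran-1(3H)-one | CCC/C=C1\OC(=O)c2c(Oc3c(O)cc(O)cc3CCCCC)cc(O)cc21
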